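Count time in this flask on a catalyst clock: the catalyst charged multiplied by the minutes run, 36.0 M·s at the asked time of the Friday's run.

in all of them: coupling partner 0.480 M

| charge | starting material | free catalyst | time |
|---|---|---|---|
| Thursday's | 0.400 M | 0.00800 M |  |
| Sunday's | 0.400 M | 0.0120 M |  |
| Wednesday's | 1.20 M | 0.00800 M |  |
| Friday's | 0.400 M | 0.0240 M | 25 min |

- Thursday's run (time / min: [starting material] / M): 3.6: 0.3626; 7.1: 0.3323; 11: 0.2956; 14: 0.2686; 18: 0.2356; 21: 0.2103; 25: 0.1806
- Sunday's run (time / min: [starting material] / M): 3.6: 0.3454; 7.1: 0.3026; 11: 0.2469; 14: 0.2123; 18: 0.1697; 21: 0.1388; 25: 0.1092
- Wednesday's run (time / min: [starting material] / M): 3.6: 1.1775; 7.1: 1.1588; 11: 1.1329; 14: 1.1145; 18: 1.0935; 21: 1.0785; 25: 1.0577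

(scatter of a reading: 0.002 M)

- reaction order in [starting material] at the outset, round the charge of the Thursday's run, defined at two percent of the starting material turned into product (one fixed amount of product, the same in the runs compared)
- reaction order in [free catalyst] at the outset, round the charge of the Thursday's run, defined at two percent of the starting material turned into product
- starting material in the Friday's run at 25 min, as a share of the starting material charged

- Overall: starting material + coupling partner -> product, with free catalyst as catalyst.
- Constant volume, constant temperature.
- Bound and free are read together.
- "The second partner" is coupling partner.
- An order is taken over about fifteen percent of the charge, up and down.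

Read the Thursday column against the Sunday column. Thursday's run at 21 min and Sunday's run at 14 min stand at one clock reading, 10.1 M·s and 10.1 M·s. They hold 0.2103 M and 0.2123 M of starting material, a gap of 2.00 mM, close to the scatter of 0.002 M. So the mean losses per minute up to those rows, set against the ratio of catalyst, read as an order of 0.974 in catalyst.

Now set Wednesday's column beside Thursday's. Over the first 7.1 min, Wednesday's run lost 0.0412 M of starting material and Thursday's run lost 0.0677 M, less from the larger charge. Between those two charges the loss reads as an order of −0.452 in starting material.

Sunday's last row stands at clock 18.0 M·s, and the Friday's run asks for twice that. Between Sunday's last two rows the logarithm of starting material falls against the clock at 5.00 M⁻¹ min⁻¹. We carry that slope on unchanged and reckon 6.10% of the charge left in the Friday's run.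

The forecast gives orders of −0.45 in starting material and 1 in catalyst and 5.5% left, below our figure, and notes: “Time-scaling also suggests no obvious catalyst death.”

The flask gives orders of −0.50 and 1.0 and 4.34% left, 1.8 percentage points under our reckoning. When the product made comes to a quarter of the starting material charged, the clock stands at 5.27 M·s in Thursday's run and 5.24 M·s in Sunday's run, against the 36.0 M·s at which the Friday's run was read.

    free catalyst + starting material ⇌ catalyst-substrate complex, settled at all times (15.60 M⁻¹)
    catalyst-substrate complex + coupling partner → product + free catalyst (6.420 M⁻¹ min⁻¹)
    starting material → decomposed substrate (0.001338 min⁻¹)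
    catalyst-substrate complex + starting material ⇌ doubly bound catalyst, settled at all times (3.660 M⁻¹)

From the charge of the Friday's run onward, catalyst-substrate complex met coupling partner and made product. Reckoned at the charge with the starting material counted as unbound, free catalyst was 6.11% of the catalyst, catalyst-substrate complex 38.1% and doubly bound catalyst, the resting state at that moment, 55.8%, more than either of the other forms. Alongside, starting material went to decomposed substrate by plain minutes, off the clock, at 0.00134 min⁻¹, which comes to 3.35% of what stood there over the 25 min of the Friday's run.

The data were computed with constants of no real substance, noise included.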